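**Retrosynthetic overview**
1. Target ⇒ last O8 desilylation and C9 esterification with (2R,3R)-epoxyangelic acid (fragment C, Sharpless epoxidation of angelyl alcohol).
2. Ten-membered carbocycle (formed second): ring-closing metathesis makes the 1(10)Z alkene from a C1 vinyl and a C10 isopropenyl group.
3. Lactone ring (formed first) and the C6–C7 bond: indium Barbier 2-(alkoxycarbonyl)allylation/lactonisation joins lactol fragment A (C1–C6) to allyl bromide fragment B (C7–C14), setting C6 and C7.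
4. Fragment A: new chiral-acid-catalysed allylboration/lactonisation of 5-hydroxy-4-methylfuranone (sets C3, holds the 4Z alkene in a butenolide). Fragment B: D-mannitol-derived glyceraldehyde acetonide (C8), Felkin isopropenyl addition (C9), Baylis–Hillman-type homologation.

Assumption: germacrane numbering is used (C6 bears the lactone oxygen, C12 is the lactone carbonyl, C11=C13 the methylene; OAc on C3, OH on C8, epoxyangelate on C9) and the SMILES is read literally as 3S,6R,7S,8R,9S, 1(10)Z,4Z, cis-fused lactone, (2R,3R)-epoxide.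

**Route**

Step 1
Reactants: 1 5-hydroxy-4-methylfuran-2(5H)-one; 2 allylboronic acid pinacol ester
Product: 5 (5S)-4-methyl-5-(prop-2-en-1-yl)furan-2(5H)-one, via open-chain formyl acid 3 (not isolated), via boryl ether 4 (not isolated)
Conditions: (S)-TRIP (5 mol %), 4 Å MS, toluene/CH2Cl2 4:1, −30 → 0 °C, then rt
Reagents that add atoms: none
Why: Proposed new method: chiral-phosphoric-acid-catalysed allylboration of a γ-hydroxybutenolide pseudo-acid with in situ lactonisation — 1 equilibrates with its ring-opened (Z)-formyl acid 3 (the form such hydroxybutenolides show in Wittig reactions), the catalyst hydrogen-bonds the pseudo-axial boronate oxygen of 2 and the formyl C–H so that allyl transfer through a closed chair transition state occurs on one aldehyde face and sets C3 as S (the (S)-catalyst is chosen by analogy with the (R)-catalyst → (R)-carbinol sense known for aryl and alkenyl aldehydes), and the Z geometry inherited from the ring lets boryl ether 4 close to butenolide 5 with loss of pinacol borate; the closest known reaction type is the chiral-phosphoric-acid-catalysed allylboration of ordinary aldehydes with allyl-Bpin, not yet shown for lactol/pseudo-acid aldehyde surrogates.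

Step 2
Reactants: 5 (5S)-4-methyl-5-(prop-2-en-1-yl)furan-2(5H)-one
Product: 6 (5S)-4-methyl-5-(prop-2-en-1-yl)-2,5-dihydrofuran-2-ol (anomer mixture)
Conditions: i-Bu2AlH (1.1 equiv), CH2Cl2, −78 °C; aq. potassium sodium tartrate work-up; used crude
Reagents that add atoms: none
Why: Partial reduction of the lactone stops at the aluminium hemiacetal at −78 °C and gives the lactol, a ring-locked masked (Z)-γ-hydroxy enal whose 4Z geometry cannot isomerise; C3 is not touched.

Step 3
Reactants: 7 1,2:5,6-di-O-isopropylidene-D-mannitol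
Product: 8 (R)-2,2-dimethyl-1,3-dioxolane-4-carbaldehyde
Conditions: NaIO4, sat. aq. NaHCO3, CH2Cl2, rt
Reagents that add atoms: none
Why: Periodate glycol cleavage of the twofold-symmetric diol releases two molecules of (R)-glyceraldehyde acetonide, whose stereocentre becomes C8 (chiral pool).

Step 4
Reactants: 8 (R)-2,2-dimethyl-1,3-dioxolane-4-carbaldehyde; 9 isopropenylmagnesium bromide
Product: 10 (1S)-1-[(4R)-2,2-dimethyl-1,3-dioxolan-4-yl]-2-methylprop-2-en-1-ol
Conditions: THF, −78 °C; chromatography to remove the minor syn isomer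
Reagents that add atoms: none
Why: Felkin–Anh (non-chelation) Grignard addition to the α-alkoxy aldehyde gives mainly the anti (erythro) carbinol (about 3–4:1), which sets C9 as S next to C8.

Step 5
Reactants: 10 (1S)-1-[(4R)-2,2-dimethyl-1,3-dioxolan-4-yl]-2-methylprop-2-en-1-ol
Product: 11 (4R)-4-[(1S)-1-[(4-methoxybenzyl)oxy]-2-methylprop-2-en-1-yl]-2,2-dimethyl-1,3-dioxolane
Conditions: NaH, PMBCl, n-Bu4NI (cat.), THF/DMF, 0 °C → rt
Reagents that add atoms: 4-methoxybenzyl chloride, COc1ccc(CCl)cc1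
Why: Williamson etherification masks O9 as a p-methoxybenzyl ether orthogonal to the silyl ether and acetate used later; no stereocentre is touched.

Step 6
Reactants: 11 (4R)-4-[(1S)-1-[(4-methoxybenzyl)oxy]-2-methylprop-2-en-1-yl]-2,2-dimethyl-1,3-dioxolane
Product: 12 (2R,3S)-3-[(4-methoxybenzyl)oxy]-4-methylpent-4-ene-1,2-diol
Conditions: AcOH/H2O 4:1, 40 °C
Reagents that add atoms: none
Why: Mild acid hydrolysis of the terminal acetonide frees the C7/C8 diol while the p-methoxybenzyl ether survives.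

Step 7
Reactants: 12 (2R,3S)-3-[(4-methoxybenzyl)oxy]-4-methylpent-4-ene-1,2-diol
Product: 13 (2R,3S)-3-[(4-methoxybenzyl)oxy]-4-methyl-1,2-bis[(triethylsilyl)oxy]pent-4-ene
Conditions: TESCl, imidazole, DMAP (cat.), CH2Cl2, 0 °C → rt
Reagents that add atoms: chlorotriethylsilane, CC[Si](Cl)(CC)CC
Why: Silyl ether formation at both hydroxyls prepares the selective oxidation of the primary position and installs the O8 protecting group that is kept to the last step.

Step 8
Reactants: 13 (2R,3S)-3-[(4-methoxybenzyl)oxy]-4-methyl-1,2-bis[(triethylsilyl)oxy]pent-4-ene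
Product: 14 (2S,3S)-3-[(4-methoxybenzyl)oxy]-4-methyl-2-[(triethylsilyl)oxy]pent-4-enal
Conditions: (COCl)2, DMSO, CH2Cl2, −78 → −30 °C; then Et3N, −78 °C → rt
Reagents that add atoms: none
Why: Under Swern conditions the primary triethylsilyl ether is cleaved by the chlorosulfonium reagent and oxidised in one operation while the secondary one is untouched, so the α-silyloxy aldehyde forms without epimerising C8.

Step 9
Reactants: 14 (2S,3S)-3-[(4-methoxybenzyl)oxy]-4-methyl-2-[(triethylsilyl)oxy]pent-4-enal; 15 methyl propiolate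
Product: 17 methyl (4R,5S)-3-hydroxy-5-[(4-methoxybenzyl)oxy]-6-methyl-2-methylidene-4-[(triethylsilyl)oxy]hept-6-enoate (both carbinol epimers), via vinylalane 16 (not isolated)
Conditions: i-Bu2AlH, N-methylmorpholine N-oxide, THF, 0 °C, then 15; then 14, 0 °C → rt
Reagents that add atoms: none
Why: Hydroalumination of the ynoate gives the α-aluminoacrylate 16, whose 1,2-addition to the aldehyde gives the Morita–Baylis–Hillman-type adduct without amine catalysis (so C8 does not epimerise); the new carbinol centre is destroyed in the next step.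

Step 10
Reactants: 17 methyl (4R,5S)-3-hydroxy-5-[(4-methoxybenzyl)oxy]-6-methyl-2-methylidene-4-[(triethylsilyl)oxy]hept-6-enoate
Product: 18 methyl (2Z,4R,5S)-2-(bromomethyl)-5-[(4-methoxybenzyl)oxy]-6-methyl-4-[(triethylsilyl)oxy]hepta-2,6-dienoate
Conditions: NBS, Me2S, CH2Cl2, 0 °C → rt
Reagents that add atoms: N-bromosuccinimide, O=C1CCC(=O)N1Br
Why: Corey–Kim-type activation of the allylic alcohol and SN2′ attack of bromide give the rearranged primary allyl bromide under thermodynamic control as the Z isomer (chain cis to CH2Br), the geometry needed for a syn-selective allylation.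

Step 11
Reactants: 19 methyl angelate
Product: 20 (Z)-2-methylbut-2-en-1-ol
Conditions: LiAlH4, Et2O, 0 °C
Reagents that add atoms: none
Why: Hydride reduction of the ester to the allylic alcohol leaves the Z alkene unchanged.

Step 12
Reactants: 20 (Z)-2-methylbut-2-en-1-ol
Product: 21 [(2S,3R)-2,3-dimethyloxiran-2-yl]methanol
Conditions: Ti(OiPr)4 (0.2 equiv), L-(+)-diethyl tartrate (0.24 equiv), t-BuOOH, 4 Å MS, CH2Cl2, −20 °C
Reagents that add atoms: tert-butyl hydroperoxide, CC(C)(C)OO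
Why: Sharpless asymmetric epoxidation with the L-(+)-tartrate ligand gives the (2S)-epoxy alcohol and, because the alkene is Z, sets both epoxide centres with CH2OH cis to the C3 methyl.

Step 13
Reactants: 21 [(2S,3R)-2,3-dimethyloxiran-2-yl]methanol
Product: 22 (2R,3R)-2,3-dimethyloxirane-2-carboxylic acid
Conditions: RuCl3·xH2O (2 mol %), NaIO4, CCl4/MeCN/H2O, 0 °C → rt
Reagents that add atoms: water, O; sodium periodate (terminal oxidant), [Na+].[O-]I(=O)(=O)=O
Why: RuO4-catalysed oxidation takes the primary alcohol to the acid without opening the epoxide; the change of the C2 descriptor from S to R is only a priority change.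

Step 14
Reactants: 6 (5S)-4-methyl-5-(prop-2-en-1-yl)-2,5-dihydrofuran-2-ol; 18 methyl (2Z,4R,5S)-2-(bromomethyl)-5-[(4-methoxybenzyl)oxy]-6-methyl-4-[(triethylsilyl)oxy]hepta-2,6-dienoate
Product: 24 (4R,5R)-5-[(1Z,3S)-3-hydroxy-2-methylhexa-1,5-dien-1-yl]-4-[(1R,2S)-2-[(4-methoxybenzyl)oxy]-3-methyl-1-[(triethylsilyl)oxy]but-3-en-1-yl]-3-methylideneoxolan-2-one, via hydroxy ester 23 (not isolated)
Conditions: In powder, THF/H2O 1:1, rt; then PPTS (cat.), CH2Cl2, rt
Reagents that add atoms: none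
Why: Indium-mediated Barbier 2-(alkoxycarbonyl)allylation of the lactol (reacting through its open (Z)-hydroxy enal form) followed by acid-catalysed lactonisation: the (Z)-allyl geometry and a closed chair transition state give the syn adduct (hence the cis-fused lactone, C6 and C7), and C8 directs the aldehyde to the allyl face anti to its C9 substituent with H8 eclipsing the allylic CH2 (A1,3 strain), which is the C7/C8 relationship of the target.

Step 15
Reactants: 24 (the C3 alcohol from step 14)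
Product: 25 (4R,5R)-5-[(1Z,3S)-3-(acetyloxy)-2-methylhexa-1,5-dien-1-yl]-4-[(1R,2S)-2-[(4-methoxybenzyl)oxy]-3-methyl-1-[(triethylsilyl)oxy]but-3-en-1-yl]-3-methylideneoxolan-2-one
Conditions: Ac2O, pyridine, DMAP (cat.), CH2Cl2, 0 °C
Reagents that add atoms: acetic anhydride, CC(=O)OC(C)=O
Why: DMAP-catalysed acetylation of the only free hydroxyl puts the acetate on C3 with retention.

Step 16
Reactants: 25 (the C3 acetate from step 15)
Product: 26 (4R,5R)-5-[(1Z,3S)-3-(acetyloxy)-2-methylhexa-1,5-dien-1-yl]-4-[(1R,2S)-2-hydroxy-3-methyl-1-[(triethylsilyl)oxy]but-3-en-1-yl]-3-methylideneoxolan-2-one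
Conditions: DDQ, CH2Cl2/pH 7 buffer 10:1, 0 °C
Reagents that add atoms: none
Why: Oxidative p-methoxybenzyl ether cleavage by DDQ frees O9 without affecting the silyl ether, the acetate or the alkenes.

Step 17
Reactants: 26 (the C9 alcohol from step 16)
Product: 27 (3S,6R,7R,8R,9S)-3-acetoxy-9-hydroxy-8-[(triethylsilyl)oxy]germacra-1(10)Z,4Z,11(13)-trien-12,6-olide
Conditions: second-generation Hoveyda–Grubbs catalyst RuCl2(=CH-C6H4-2-O-i-Pr)(H2IMes) (15 mol %), 1,4-benzoquinone (30 mol %), toluene (1 mM), 80 °C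
Reagents that add atoms: none
Why: Ring-closing metathesis: the ruthenium alkylidene forms at the monosubstituted C1 alkene and closes onto the isopropenyl group, helped by the free allylic C9 hydroxyl, and the ten-membered ring that already holds the 4Z alkene and the cis-fused lactone accepts the new trisubstituted alkene only as the ring-cis (Z) isomer.

Step 18
Reactants: 27 (the macrocyclic C9 alcohol from step 17); 22 (2R,3R)-2,3-dimethyloxirane-2-carboxylic acid
Product: 29 (3S,6R,7R,8R,9S)-3-acetoxy-9-{[(2R,3R)-2,3-dimethyloxiran-2-yl]carbonyloxy}-8-[(triethylsilyl)oxy]germacra-1(10)Z,4Z,11(13)-trien-12,6-olide, via mixed anhydride 28 (not isolated)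
Conditions: 22, 2,4,6-trichlorobenzoyl chloride, Et3N, toluene, rt; then 27, DMAP, rt → 40 °C
Reagents that add atoms: none
Why: Yamaguchi esterification: mixed anhydride 28 transfers the hindered epoxy acyl group through its acyl-DMAP salt to the only free hydroxyl (C9) with retention at all centres.

Step 19
Reactants: 29 (the silyl-protected ester from step 18)
Product: 30 (3S,6R,7S,8R,9S)-3-acetoxy-9-{[(2R,3R)-2,3-dimethyloxiran-2-yl]carbonyloxy}-8-hydroxygermacra-1(10)Z,4Z,11(13)-trien-12,6-olide (CNP0137407.4)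
Conditions: HF·pyridine, pyridine, THF, 0 °C → rt
Reagents that add atoms: none
Why: Fluoride-induced desilylation under buffered, mildly acidic conditions frees O8 without acyl migration from O9, epoxide opening or conjugate addition to the methylene lactone.

**Compound list**
1 | 5-hydroxy-4-methylfuran-2(5H)-one | CC1=CC(=O)OC1O | starting material
2 | allylboronic acid pinacol ester | C=CCB1OC(C)(C)C(C)(C)O1 | starting material
3 | (Z)-3-methyl-4-oxobut-2-enoic acid (open form of 1) | OC(=O)/C=C(/C)C=O | intermediate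
4 | (2Z,4S)-3-methyl-4-[(4,4,5,5-tetramethyl-1,3,2-dioxaborolan-2-yl)oxy]hepta-2,6-dienoic acid | OC(=O)/C=C(/C)[C@@H](OB1OC(C)(C)C(C)(C)O1)CC=C | intermediate
5 | (5S)-4-methyl-5-(prop-2-en-1-yl)furan-2(5H)-one | O=C1C=C(C)[C@H](CC=C)O1 | intermediate
6 | (5S)-4-methyl-5-(prop-2-en-1-yl)-2,5-dihydrofuran-2-ol (anomers) | OC1C=C(C)[C@H](CC=C)O1 | intermediate
7 | 1,2:5,6-di-O-isopropylidene-D-mannitol | CC1(C)OC[C@@H](O1)[C@@H](O)[C@H](O)[C@H]1COC(C)(C)O1 | starting material
8 | (R)-2,2-dimethyl-1,3-dioxolane-4-carbaldehyde | O=C[C@H]1COC(C)(C)O1 | intermediate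
9 | isopropenylmagnesium bromide | C=C(C)[Mg]Br | starting material
10 | (1S)-1-[(4R)-2,2-dimethyl-1,3-dioxolan-4-yl]-2-methylprop-2-en-1-ol | C=C(C)[C@H](O)[C@H]1COC(C)(C)O1 | intermediate
11 | (4R)-4-[(1S)-1-[(4-methoxybenzyl)oxy]-2-methylprop-2-en-1-yl]-2,2-dimethyl-1,3-dioxolane | C=C(C)[C@H](OCc1ccc(OC)cc1)[C@H]1COC(C)(C)O1 | intermediate
12 | (2R,3S)-3-[(4-methoxybenzyl)oxy]-4-methylpent-4-ene-1,2-diol | C=C(C)[C@H](OCc1ccc(OC)cc1)[C@H](O)CO | intermediate
13 | (2R,3S)-3-[(4-methoxybenzyl)oxy]-4-methyl-1,2-bis[(triethylsilyl)oxy]pent-4-ene | C=C(C)[C@H](OCc1ccc(OC)cc1)[C@H](O[Si](CC)(CC)CC)CO[Si](CC)(CC)CC | intermediate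
14 | (2S,3S)-3-[(4-methoxybenzyl)oxy]-4-methyl-2-[(triethylsilyl)oxy]pent-4-enal | C=C(C)[C@H](OCc1ccc(OC)cc1)[C@H](O[Si](CC)(CC)CC)C=O | intermediate
15 | methyl propiolate | C#CC(=O)OC | starting material
16 | methyl 2-[bis(2-methylpropyl)alumanyl]prop-2-enoate | C=C([Al](CC(C)C)CC(C)C)C(=O)OC | intermediate
17 | methyl (4R,5S)-3-hydroxy-5-[(4-methoxybenzyl)oxy]-6-methyl-2-methylidene-4-[(triethylsilyl)oxy]hept-6-enoate (carbinol epimers) | C=C(C)[C@H](OCc1ccc(OC)cc1)[C@H](O[Si](CC)(CC)CC)C(O)C(=C)C(=O)OC | intermediate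
18 | methyl (2Z,4R,5S)-2-(bromomethyl)-5-[(4-methoxybenzyl)oxy]-6-methyl-4-[(triethylsilyl)oxy]hepta-2,6-dienoate | C=C(C)[C@H](OCc1ccc(OC)cc1)[C@H](O[Si](CC)(CC)CC)/C=C(\CBr)C(=O)OC | intermediate
19 | methyl angelate, methyl (Z)-2-methylbut-2-enoate | C/C=C(/C)C(=O)OC | starting material
20 | (Z)-2-methylbut-2-en-1-ol | C/C=C(/C)CO | intermediate
21 | [(2S,3R)-2,3-dimethyloxiran-2-yl]methanol | OC[C@]1(C)O[C@@H]1C | intermediate
22 | (2R,3R)-2,3-dimethyloxirane-2-carboxylic acid | OC(=O)[C@]1(C)O[C@@H]1C | intermediate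
23 | methyl (3R,4R,5Z,7S)-4,7-dihydroxy-3-[(1R,2S)-2-[(4-methoxybenzyl)oxy]-3-methyl-1-[(triethylsilyl)oxy]but-3-en-1-yl]-6-methyl-2-methylidenedeca-5,9-dienoate | C=C(C)[C@H](OCc1ccc(OC)cc1)[C@H](O[Si](CC)(CC)CC)[C@H](C(=C)C(=O)OC)[C@H](O)/C=C(/C)[C@@H](O)CC=C | intermediate
24 | (4R,5R)-5-[(1Z,3S)-3-hydroxy-2-methylhexa-1,5-dien-1-yl]-4-[(1R,2S)-2-[(4-methoxybenzyl)oxy]-3-methyl-1-[(triethylsilyl)oxy]but-3-en-1-yl]-3-methylideneoxolan-2-one | C=C1C(=O)O[C@H](/C=C(/C)[C@@H](O)CC=C)[C@@H]1[C@@H](O[Si](CC)(CC)CC)[C@@H](OCc2ccc(OC)cc2)C(C)=C | intermediate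
25 | (4R,5R)-5-[(1Z,3S)-3-(acetyloxy)-2-methylhexa-1,5-dien-1-yl]-4-[(1R,2S)-2-[(4-methoxybenzyl)oxy]-3-methyl-1-[(triethylsilyl)oxy]but-3-en-1-yl]-3-methylideneoxolan-2-one | C=C1C(=O)O[C@H](/C=C(/C)[C@@H](OC(C)=O)CC=C)[C@@H]1[C@@H](O[Si](CC)(CC)CC)[C@@H](OCc2ccc(OC)cc2)C(C)=C | intermediate
26 | (4R,5R)-5-[(1Z,3S)-3-(acetyloxy)-2-methylhexa-1,5-dien-1-yl]-4-[(1R,2S)-2-hydroxy-3-methyl-1-[(triethylsilyl)oxy]but-3-en-1-yl]-3-methylideneoxolan-2-one | C=C1C(=O)O[C@H](/C=C(/C)[C@@H](OC(C)=O)CC=C)[C@@H]1[C@@H](O[Si](CC)(CC)CC)[C@@H](O)C(C)=C | intermediate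
27 | (3S,6R,7R,8R,9S)-3-acetoxy-9-hydroxy-8-[(triethylsilyl)oxy]germacra-1(10)Z,4Z,11(13)-trien-12,6-olide | C=C1C(=O)O[C@@H]2/C=C(/C)[C@@H](OC(C)=O)C/C=C(/C)[C@H](O)[C@H](O[Si](CC)(CC)CC)[C@H]12 | intermediate
28 | (2R,3R)-2,3-dimethyloxirane-2-carboxylic 2,4,6-trichlorobenzoic anhydride | O=C(OC(=O)c1c(Cl)cc(Cl)cc1Cl)[C@]2(C)O[C@@H]2C | intermediate
29 | (3S,6R,7R,8R,9S)-3-acetoxy-9-{[(2R,3R)-2,3-dimethyloxiran-2-yl]carbonyloxy}-8-[(triethylsilyl)oxy]germacra-1(10)Z,4Z,11(13)-trien-12,6-olide | C=C1C(=O)O[C@@H]2/C=C(/C)[C@@H](OC(C)=O)C/C=C(/C)[C@H](OC(=O)[C@]3(C)O[C@@H]3C)[C@H](O[Si](CC)(CC)CC)[C@H]12 | intermediate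
30 | (3S,6R,7S,8R,9S)-3-acetoxy-9-{[(2R,3R)-2,3-dimethyloxiran-2-yl]carbonyloxy}-8-hydroxygermacra-1(10)Z,4Z,11(13)-trien-12,6-olide | C=C1C(=O)O[C@@H]2/C=C(/C)[C@@H](OC(C)=O)C/C=C(/C)[C@H](OC(=O)[C@]3(C)O[C@@H]3C)[C@H](O)[C@H]12 | target

**Totals**
Total steps: 19. Longest linear sequence: 14 (steps 3–10, then 14–19).

**Three steps most likely to fail**

Step 1 (the proposed new allylboration). The open aldehyde form of 1 is present only in small amounts, and an uncatalysed or carboxylic-acid-assisted background reaction could erode the enantiomeric excess. Fallback by known chemistry, from 1 back to 5: 1 is converted with TMSCHN2 (MeOH/toluene, 0 °C) into its open-chain normal ester, methyl (Z)-3-methyl-4-oxobut-2-enoate F1. Brown allylation of F1 with (−)-Ipc2B(allyl) (Et2O, −78 °C, perborate work-up) gives methyl (2Z,4S)-4-hydroxy-3-methylhepta-2,6-dienoate F2, whose Z-disposed hydroxyl and ester close (cat. PPTS) to 5.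

Step 14 (Barbier union). The lactol may dehydrate to 2-allyl-3-methylfuran before it is trapped, and the C7/C8 facial preference rests on an A1,3-strain model rather than a direct precedent. The silyl ether (not an ester) on O8 is what keeps the allylindium from 1,4-elimination. Fallback, from 5 back to 25, with an acyclic, fully protected aldehyde and zinc:
- i-Bu2AlH (2.5 equiv, CH2Cl2, −78 → 0 °C) reduces 5 to (2Z,4S)-3-methylhepta-2,6-diene-1,4-diol F3.
- TBSCl/imidazole (−20 °C) gives the primary silyl ether (2Z,4S)-1-[(tert-butyldimethylsilyl)oxy]-3-methylhepta-2,6-dien-4-ol F4.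
- Ac2O/pyridine gives the acetate F5.
- HF·pyridine frees the primary alcohol (2Z,4S)-1-hydroxy-3-methylhepta-2,6-dien-4-yl acetate F6.
- Buffered Dess–Martin oxidation gives the (Z)-enal (2Z,4S)-3-methyl-1-oxohepta-2,6-dien-4-yl acetate F7.
- Zinc-mediated Barbier reaction of F7 with 18 (Zn dust, THF/sat. aq. NH4Cl, rt) gives the hydroxy ester F8, which lactonises with cat. PPTS directly to 25.

Step 17 (ring-closing metathesis to a trisubstituted alkene in a ten-membered ring). The isopropenyl group is hindered and dimerisation can compete. Fallback, from 26 back to 27, moving the ring closure to an enone: Dess–Martin periodinane oxidises 26 to the isopropenyl ketone F9. Its C9 is planar and less hindered, and metathesis (second-generation Hoveyda–Grubbs catalyst, toluene, 80 °C) gives a conjugated product, the macrocyclic (Z)-enone F10. Reagent-controlled 1,2-reduction with (S)-Me-CBS oxazaborolidine/catecholborane (toluene, −78 °C) returns the 9S alcohol 27.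

**Further compounds**
F1 | step 1 | methyl (Z)-3-methyl-4-oxobut-2-enoate | COC(=O)/C=C(/C)C=O
F2 | step 1 | methyl (2Z,4S)-4-hydroxy-3-methylhepta-2,6-dienoate | COC(=O)/C=C(/C)[C@@H](O)CC=C
F3 | step 14 | (2Z,4S)-3-methylhepta-2,6-diene-1,4-diol | OC/C=C(/C)[C@@H](O)CC=C
F4 | step 14 | (2Z,4S)-1-[(tert-butyldimethylsilyl)oxy]-3-methylhepta-2,6-dien-4-ol | CC(C)(C)[Si](C)(C)OC/C=C(/C)[C@@H](O)CC=C
F5 | step 14 | (2Z,4S)-1-[(tert-butyldimethylsilyl)oxy]-3-methylhepta-2,6-dien-4-yl acetate | CC(C)(C)[Si](C)(C)OC/C=C(/C)[C@@H](OC(C)=O)CC=C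
F6 | step 14 | (2Z,4S)-1-hydroxy-3-methylhepta-2,6-dien-4-yl acetate | OC/C=C(/C)[C@@H](OC(C)=O)CC=C
F7 | step 14 | (2Z,4S)-3-methyl-1-oxohepta-2,6-dien-4-yl acetate | O=C/C=C(/C)[C@@H](OC(C)=O)CC=C
F8 | step 14 | methyl (3R,4R,5Z,7S)-7-(acetyloxy)-4-hydroxy-3-[(1R,2S)-2-[(4-methoxybenzyl)oxy]-3-methyl-1-[(triethylsilyl)oxy]but-3-en-1-yl]-6-methyl-2-methylidenedeca-5,9-dienoate | C=C(C)[C@H](OCc1ccc(OC)cc1)[C@H](O[Si](CC)(CC)CC)[C@H](C(=C)C(=O)OC)[C@H](O)/C=C(/C)[C@@H](OC(C)=O)CC=C
F9 | step 17 | (4R,5R)-5-[(1Z,3S)-3-(acetyloxy)-2-methylhexa-1,5-dien-1-yl]-4-[(1R)-3-methyl-2-oxo-1-[(triethylsilyl)oxy]but-3-en-1-yl]-3-methylideneoxolan-2-one | C=C1C(=O)O[C@H](/C=C(/C)[C@@H](OC(C)=O)CC=C)[C@@H]1[C@@H](O[Si](CC)(CC)CC)C(=O)C(C)=C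
F10 | step 17 | (3S,6R,7R,8R)-3-acetoxy-9-oxo-8-[(triethylsilyl)oxy]germacra-1(10)Z,4Z,11(13)-trien-12,6-olide | C=C1C(=O)O[C@@H]2/C=C(/C)[C@@H](OC(C)=O)C/C=C(/C)C(=O)[C@H](O[Si](CC)(CC)CC)[C@H]12
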